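**Plan**

Labels: ring A is the central benzene, with C1 bearing the methide carbon C7, C2 bearing ring B (the 2,4-dihydroxyphenyl ring), C3 and C4 bearing H, C5 bearing CH2OH and C6 bearing the alkyne carbon C8; C9 is the alkyne carbon on the 4-hydroxyphenyl ring.
Retrosynthesis: the quinone methide is a deprotected, dehydrated triaryl carbinol; the C9–aryl bond is cut (Sonogashira), then C8≡C9 (one-carbon homologation of a lactol), which leads back to a 3,3-diarylphthalide whose lactone joins C7 and C8 through oxygen.
Enabling feature: C7 and C8 sit on the neighbouring ring atoms C1 and C6 and the C3–C4 edge carries only hydrogen, so ring A can be cut at C1–C6, C2–C3 and C4–C5 into a C7–O–C8(=O)-tethered 1,6-diyne plus acetylene.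
Forward: aryl alkyne, diaryl ketone and ynoyl chloride are joined in one pot to the diyne ester; one [2+2+2] closes the lactone and ring A together; then lactone to lactol, lactol to terminal alkyne, alkyne to diaryl alkyne, and acid unmasks the phenols and dehydrates the carbinol.
Stereochemistry: the target has no stereocentre and no configurable double bond (the dienone ring is symmetric about the exocyclic C=C); the lactol centre is racemic and transient.

Key step: step 7

Remark: the open quinone methide with the free resorcinol ring is taken as the stable form of the fully deprotected compound, as the target is drawn; tert-butyldimethyl(prop-2-yn-1-yloxy)silane is taken as a commercial material.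

**Route**

Step 1
Reactants: 1 2,4-dihydroxybenzaldehyde
Product: 2 2,4-bis(methoxymethoxy)benzaldehyde
Conditions: MOMCl, i-Pr2NEt, CH2Cl2, 0 °C to rt
Reagents that add atoms: chloromethyl methyl ether, COCCl
Why: O-alkylation of both phenols with an α-chloro ether under amine base (MOM protection) is routine for hydroxybenzaldehydes, and MOM is chosen because it survives organolithium, hydride and carbonate conditions and is removed by mild acid at the end.

Step 2
Reactants: 2 2,4-bis(methoxymethoxy)benzaldehyde
Product: 3 1-ethynyl-2,4-bis(methoxymethoxy)benzene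
Conditions: dimethyl (1-diazo-2-oxopropyl)phosphonate, K2CO3, MeOH, 0 °C to rt
Reagents that add atoms: dimethyl (1-diazo-2-oxopropyl)phosphonate, COP(=O)(OC)C(=[N+]=[N-])C(C)=O
Why: Ohira–Bestmann homologation turns an aryl aldehyde into the terminal alkyne by olefination with the diazophosphonate anion, loss of N2 and 1,2-hydride shift, under conditions that leave MOM ethers untouched.

Step 3
Reactants: 4 4,4'-dihydroxybenzophenone
Product: 5 bis[4-(methoxymethoxy)phenyl]methanone
Conditions: MOMCl, i-Pr2NEt, DMF, 0 °C to rt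
Reagents that add atoms: chloromethyl methyl ether, COCCl
Why: The same MOM protection of two unhindered phenols should proceed cleanly and gives a non-enolizable diaryl ketone for the acetylide addition.

Step 4
Reactants: 6 tert-butyldimethyl(prop-2-yn-1-yloxy)silane
Product: 8 4-(tert-butyldimethylsilyloxy)but-2-ynoic acid, via lithium acetylide 7 (not isolated)
Conditions: n-BuLi, THF, −78 °C; CO2, −78 to 0 °C; cold 1 M HCl to pH 3
Reagents that add atoms: carbon dioxide, O=C=O
Why: Deprotonation of a terminal alkyne and carboxylation of the lithium acetylide is the standard route to alk-2-ynoic acids, and the primary silyl ether tolerates the brief cold acidification.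

Step 5
Reactants: 8 4-(tert-butyldimethylsilyloxy)but-2-ynoic acid
Product: 9 4-(tert-butyldimethylsilyloxy)but-2-ynoyl chloride
Conditions: 1-chloro-N,N,2-trimethylprop-1-en-1-amine, CH2Cl2, 0 °C to rt; concentrated and used crude in THF
Reagents that add atoms: 1-chloro-N,N,2-trimethylprop-1-en-1-amine, CC(C)=C(Cl)N(C)C
Why: Acid chloride formation with the α-chloroenamine is neutral and gives only an amide by-product, so no HCl is released that could cleave the silyl ether or add across the ynoate.

Step 6
Reactants: 3 1-ethynyl-2,4-bis(methoxymethoxy)benzene; 5 bis[4-(methoxymethoxy)phenyl]methanone; 9 4-(tert-butyldimethylsilyloxy)but-2-ynoyl chloride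
Product: 12 3-[2,4-bis(methoxymethoxy)phenyl]-1,1-bis[4-(methoxymethoxy)phenyl]prop-2-yn-1-yl 4-(tert-butyldimethylsilyloxy)but-2-ynoate, via lithium arylacetylide 10 (not isolated), via lithium propargylic alkoxide 11 (not isolated)
Conditions: 3, n-BuLi, THF, −78 °C; 5, −78 to 0 °C; 9, −78 to 0 °C; cold aq. NaHCO3; short column on Et3N-deactivated silica
Reagents that add atoms: none
Why: 1,2-Addition of a lithium acetylide to a diaryl ketone followed by O-acylation of the tertiary lithium alkoxide with an acid chloride is an established one-pot way to hindered propargylic esters, and the base-buffered work-up is chosen to keep the ionizable ester intact.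

Step 7
Reactants: 12 3-[2,4-bis(methoxymethoxy)phenyl]-1,1-bis[4-(methoxymethoxy)phenyl]prop-2-yn-1-yl 4-(tert-butyldimethylsilyloxy)but-2-ynoate; 13 acetylene
Product: 14 4-[2,4-bis(methoxymethoxy)phenyl]-7-[(tert-butyldimethylsilyloxy)methyl]-3,3-bis[4-(methoxymethoxy)phenyl]-2-benzofuran-1(3H)-one
Conditions: RhCl(PPh3)3 (10 mol %), acetylene (1 atm), toluene, 50 °C
Reagents that add atoms: none
Why: After loss of a phosphine, monovalent rhodium binds both alkynes of the 1,6-diyne and undergoes oxidative cyclization to a rhodacyclopentadiene of trivalent rhodium, which forms C1–C6; acetylene then inserts and reductive elimination forms C2–C3 and C4–C5 and regenerates monovalent rhodium. The closest known reaction type is the rhodium- or ruthenium-catalysed [2+2+2] cycloaddition of propargyl alkynoates with alkynes, acetylene included, which gives phthalides. The lactone ring closes by metal-templated coupling of the two tethered alkyne carbons, helped by the gem-diaryl effect at C7, and ring A closes as an all-sp2 six-membered ring by two-carbon insertion and reductive elimination. No stereocentre is formed. The step needs cross-cyclotrimerization to beat self-reaction and needs the tertiary propargylic C–O bond to stay intact: the tether makes the first metallacycle form fast, acetylene is small, symmetric and in excess so no regiochemical issue arises and it intercepts the metallacycle before a second hindered internal diyne can, and the neutral chloride complex in toluene offers no Lewis acid to ionize the ester.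

Step 8
Reactants: 14 4-[2,4-bis(methoxymethoxy)phenyl]-7-[(tert-butyldimethylsilyloxy)methyl]-3,3-bis[4-(methoxymethoxy)phenyl]-2-benzofuran-1(3H)-one
Product: 15 4-[2,4-bis(methoxymethoxy)phenyl]-7-[(tert-butyldimethylsilyloxy)methyl]-3,3-bis[4-(methoxymethoxy)phenyl]-1,3-dihydro-2-benzofuran-1-ol (racemic)
Conditions: i-Bu2AlH (DIBAL-H), CH2Cl2, −78 °C; aq. potassium sodium tartrate
Reagents that add atoms: none
Why: Partial reduction of a lactone with DIBAL-H at low temperature stops at the aluminium hemiacetal and gives the lactol on work-up, with silyl and MOM ethers inert and the new hemiacetal centre racemic and destroyed in the next step.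

Step 9
Reactants: 15 4-[2,4-bis(methoxymethoxy)phenyl]-7-[(tert-butyldimethylsilyloxy)methyl]-3,3-bis[4-(methoxymethoxy)phenyl]-1,3-dihydro-2-benzofuran-1-ol
Product: 17 {6-[2,4-bis(methoxymethoxy)phenyl]-3-[(tert-butyldimethylsilyloxy)methyl]-2-ethynylphenyl}bis[4-(methoxymethoxy)phenyl]methanol, via ring-opened hydroxy aldehyde 16 (not isolated)
Conditions: dimethyl (1-diazo-2-oxopropyl)phosphonate, K2CO3, MeOH/THF, rt to 40 °C
Reagents that add atoms: dimethyl (1-diazo-2-oxopropyl)phosphonate, COP(=O)(OC)C(=[N+]=[N-])C(C)=O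
Why: In the Ohira–Bestmann homologation of a lactol, the base opens the ring to hydroxy aldehyde 16, which is trapped irreversibly by the diazophosphonate anion, and loss of dimethyl phosphate and N2 with 1,2-hydride shift gives the terminal alkyne, so C8 becomes the ring-bound alkyne carbon.

Step 10
Reactants: 17 {6-[2,4-bis(methoxymethoxy)phenyl]-3-[(tert-butyldimethylsilyloxy)methyl]-2-ethynylphenyl}bis[4-(methoxymethoxy)phenyl]methanol; 18 4-iodophenol
Product: 19 4-{[2-{hydroxybis[4-(methoxymethoxy)phenyl]methyl}-3-[2,4-bis(methoxymethoxy)phenyl]-6-[(tert-butyldimethylsilyloxy)methyl]phenyl]ethynyl}phenol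
Conditions: Pd(PPh3)2Cl2 (5 mol %), CuI (5 mol %), Et3N/THF, degassed, 45 °C
Reagents that add atoms: none
Why: Sonogashira coupling of a terminal aryl alkyne with an aryl iodide under zerovalent palladium and copper co-catalysis tolerates free phenols and tertiary alcohols, and the neighbouring CH2OH stays silylated so that only the hindered tertiary hydroxyl could compete by cyclization.

Step 11
Reactants: 19 4-{[2-{hydroxybis[4-(methoxymethoxy)phenyl]methyl}-3-[2,4-bis(methoxymethoxy)phenyl]-6-[(tert-butyldimethylsilyloxy)methyl]phenyl]ethynyl}phenol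
Product: 21 Selaginellin F, via deprotected triaryl carbinol 20 (not isolated)
Conditions: conc. aq. HCl, MeOH/THF, 45 °C; then aq. NaHCO3
Reagents that add atoms: none
Why: Acid-catalysed acetal exchange removes the four aryl MOM ethers (methanol traps the formaldehyde unit as dimethoxymethane and so protects the resorcinol ring) and the primary silyl ether, and the same acid ionizes the bis(4-hydroxyphenyl)carbinol 20 to a trityl-type cation that loses a phenolic proton on neutralization to give the quinone methide (E1-type dehydration, fuchsone formation).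

**Compound list**

1 | 2,4-dihydroxybenzaldehyde | O=Cc1ccc(O)cc1O | starting material
2 | 2,4-bis(methoxymethoxy)benzaldehyde | O=Cc1ccc(OCOC)cc1OCOC | intermediate
3 | 1-ethynyl-2,4-bis(methoxymethoxy)benzene | C#Cc1ccc(OCOC)cc1OCOC | intermediate
4 | 4,4'-dihydroxybenzophenone | O=C(c1ccc(O)cc1)c1ccc(O)cc1 | starting material
5 | bis[4-(methoxymethoxy)phenyl]methanone | O=C(c1ccc(OCOC)cc1)c1ccc(OCOC)cc1 | intermediate
6 | tert-butyldimethyl(prop-2-yn-1-yloxy)silane | C#CCO[Si](C)(C)C(C)(C)C | starting material
7 | lithium 3-(tert-butyldimethylsilyloxy)prop-1-yn-1-ide (not isolated) | [Li]C#CCO[Si](C)(C)C(C)(C)C | intermediate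
8 | 4-(tert-butyldimethylsilyloxy)but-2-ynoic acid | OC(=O)C#CCO[Si](C)(C)C(C)(C)C | intermediate
9 | 4-(tert-butyldimethylsilyloxy)but-2-ynoyl chloride | ClC(=O)C#CCO[Si](C)(C)C(C)(C)C | intermediate
10 | lithium [2,4-bis(methoxymethoxy)phenyl]acetylide (not isolated) | [Li]C#Cc1ccc(OCOC)cc1OCOC | intermediate
11 | lithium 3-[2,4-bis(methoxymethoxy)phenyl]-1,1-bis[4-(methoxymethoxy)phenyl]prop-2-yn-1-olate (not isolated) | [Li]OC(C#Cc1ccc(OCOC)cc1OCOC)(c1ccc(OCOC)cc1)c1ccc(OCOC)cc1 | intermediate
12 | 3-[2,4-bis(methoxymethoxy)phenyl]-1,1-bis[4-(methoxymethoxy)phenyl]prop-2-yn-1-yl 4-(tert-butyldimethylsilyloxy)but-2-ynoate | COCOc1ccc(C#CC(OC(=O)C#CCO[Si](C)(C)C(C)(C)C)(c2ccc(OCOC)cc2)c2ccc(OCOC)cc2)c(OCOC)c1 | intermediate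
13 | acetylene | C#C | starting material
14 | 4-[2,4-bis(methoxymethoxy)phenyl]-7-[(tert-butyldimethylsilyloxy)methyl]-3,3-bis[4-(methoxymethoxy)phenyl]-2-benzofuran-1(3H)-one | COCOc1ccc(-c2ccc(CO[Si](C)(C)C(C)(C)C)c3C(=O)OC(c4ccc(OCOC)cc4)(c4ccc(OCOC)cc4)c23)c(OCOC)c1 | intermediate
15 | 4-[2,4-bis(methoxymethoxy)phenyl]-7-[(tert-butyldimethylsilyloxy)methyl]-3,3-bis[4-(methoxymethoxy)phenyl]-1,3-dihydro-2-benzofuran-1-ol (racemic lactol) | COCOc1ccc(-c2ccc(CO[Si](C)(C)C(C)(C)C)c3C(O)OC(c4ccc(OCOC)cc4)(c4ccc(OCOC)cc4)c23)c(OCOC)c1 | intermediate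
16 | 3-[2,4-bis(methoxymethoxy)phenyl]-6-[(tert-butyldimethylsilyloxy)methyl]-2-{hydroxybis[4-(methoxymethoxy)phenyl]methyl}benzaldehyde (open form of 15, not isolated) | COCOc1ccc(-c2ccc(CO[Si](C)(C)C(C)(C)C)c(C=O)c2C(O)(c2ccc(OCOC)cc2)c2ccc(OCOC)cc2)c(OCOC)c1 | intermediate
17 | {6-[2,4-bis(methoxymethoxy)phenyl]-3-[(tert-butyldimethylsilyloxy)methyl]-2-ethynylphenyl}bis[4-(methoxymethoxy)phenyl]methanol | COCOc1ccc(-c2ccc(CO[Si](C)(C)C(C)(C)C)c(C#C)c2C(O)(c2ccc(OCOC)cc2)c2ccc(OCOC)cc2)c(OCOC)c1 | intermediate
18 | 4-iodophenol | Oc1ccc(I)cc1 | starting material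
19 | 4-{[2-{hydroxybis[4-(methoxymethoxy)phenyl]methyl}-3-[2,4-bis(methoxymethoxy)phenyl]-6-[(tert-butyldimethylsilyloxy)methyl]phenyl]ethynyl}phenol | COCOc1ccc(-c2ccc(CO[Si](C)(C)C(C)(C)C)c(C#Cc3ccc(O)cc3)c2C(O)(c2ccc(OCOC)cc2)c2ccc(OCOC)cc2)c(OCOC)c1 | intermediate
20 | 2'-[bis(4-hydroxyphenyl)(hydroxy)methyl]-4'-(hydroxymethyl)-3'-[(4-hydroxyphenyl)ethynyl]biphenyl-2,4-diol (not isolated) | OCc1ccc(-c2ccc(O)cc2O)c(C(O)(c2ccc(O)cc2)c2ccc(O)cc2)c1C#Cc1ccc(O)cc1 | intermediate
21 | Selaginellin F, 4-{[2',4'-dihydroxy-4-(hydroxymethyl)-3-[(4-hydroxyphenyl)ethynyl]biphenyl-2-yl](4-hydroxyphenyl)methylidene}cyclohexa-2,5-dien-1-one (achiral) | O=C1C=CC(=C(c2ccc(O)cc2)c2c(-c3ccc(O)cc3O)ccc(CO)c2C#Cc2ccc(O)cc2)C=C1 | target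

**Count and risks**

Total steps: 11. Longest linear sequence: 8 steps (steps 1, 2, 6, 7, 8, 9, 10, 11; the branch through steps 4, 5, 6 to 11 is equally long).

Steps most likely to fail:

1. Step 7. Self-cyclotrimerization of the diyne, which is substituted at both alkyne termini and therefore slow, may outpace uptake of sparingly soluble acetylene, and prolonged heating with rhodium invites acyloxy shift of the tertiary propargylic ester. Fallback: setting out from 12, the two-carbon partner is changed from the gas to liquid vinyl acetate, used in large excess as an acetylene equivalent with the cationic monovalent-rhodium catalyst [Rh(cod)2]BF4/BINAP in CH2Cl2 at rt. The formal [2+2+2] of diyne and enol acetate gives the cyclohexadiene cycloadduct 4-[2,4-bis(methoxymethoxy)phenyl]-7-[(tert-butyldimethylsilyloxy)methyl]-3,3-bis[4-(methoxymethoxy)phenyl]-1-oxo-1,3,5,6-tetrahydro-2-benzofuran-5-yl acetate F1 (racemic; the acetate may sit on either carbon of the new CH–CH2 edge, and both isomers give the same arene). It is expected to lose acetic acid in the flask and so arrive at 14.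

2. Step 6. The hindered tertiary alkoxide may add in conjugate fashion to the ynoyl chloride or react too slowly, and the tertiary bis(alkoxyphenyl)propargylic ester may ionize during work-up or chromatography. Fallback: the ester tether is turned round so that no tertiary propargylic ester is needed, with the same three ring A bonds formed. Setting out from 3 and 6, acetylide 10 is carboxylated with CO2 to 3-[2,4-bis(methoxymethoxy)phenyl]prop-2-ynoic acid F2. Acetylide 7 is hydroxymethylated with paraformaldehyde to 4-(tert-butyldimethylsilyloxy)but-2-yn-1-ol F3. Steglich esterification (DCC, DMAP, CH2Cl2, 0 °C) gives 4-(tert-butyldimethylsilyloxy)but-2-yn-1-yl 3-[2,4-bis(methoxymethoxy)phenyl]prop-2-ynoate F4. RhCl(PPh3)3 and acetylene 13 then give 7-[2,4-bis(methoxymethoxy)phenyl]-4-[(tert-butyldimethylsilyloxy)methyl]-2-benzofuran-1(3H)-one F5, in which C7 is the lactone carbonyl and C8 the lactone CH2. Double addition of 4-(methoxymethoxy)phenyllithium (from commercial 1-bromo-4-(methoxymethoxy)benzene and n-BuLi, THF, −78 to 0 °C) opens the lactone to {6-[2,4-bis(methoxymethoxy)phenyl]-3-[(tert-butyldimethylsilyloxy)methyl]-2-(hydroxymethyl)phenyl}bis[4-(methoxymethoxy)phenyl]methanol F6. Oxidation of its primary benzylic alcohol with MnO2 in CH2Cl2 gives hydroxy aldehyde 16, which closes to lactol 15, where the route is rejoined before step 9.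

3. Step 9. The gem-diaryl lactol may stay closed, so that the hindered aldehyde is present only in traces and the diazophosphonate anion decays before it olefinates; the neighbouring carbinol oxygen may also add to the nascent unsaturated carbon. Fallback: setting out from 15, a Wittig dibromomethylenation with Ph3P=CBr2 (from (dibromomethyl)triphenylphosphonium bromide and KOt-Bu, THF) draws the ring–chain equilibrium to {6-[2,4-bis(methoxymethoxy)phenyl]-3-[(tert-butyldimethylsilyloxy)methyl]-2-(2,2-dibromoethenyl)phenyl}bis[4-(methoxymethoxy)phenyl]methanol F7. Treatment with n-BuLi (3 equiv, THF, −78 °C; second stage of the Corey–Fuchs sequence with Fritsch–Buttenberg–Wiechell rearrangement) and quenching with aq. NH4Cl gives 17.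

**Further compounds**

F1 | step 7 | 4-[2,4-bis(methoxymethoxy)phenyl]-7-[(tert-butyldimethylsilyloxy)methyl]-3,3-bis[4-(methoxymethoxy)phenyl]-1-oxo-1,3,5,6-tetrahydro-2-benzofuran-5-yl acetate (racemic) | COCOc1ccc(C2=C3C(=C(CO[Si](C)(C)C(C)(C)C)CC2OC(C)=O)C(=O)OC3(c2ccc(OCOC)cc2)c2ccc(OCOC)cc2)c(OCOC)c1
F2 | step 6 | 3-[2,4-bis(methoxymethoxy)phenyl]prop-2-ynoic acid | OC(=O)C#Cc1ccc(OCOC)cc1OCOC
F3 | step 6 | 4-(tert-butyldimethylsilyloxy)but-2-yn-1-ol | OCC#CCO[Si](C)(C)C(C)(C)C
F4 | step 6 | 4-(tert-butyldimethylsilyloxy)but-2-yn-1-yl 3-[2,4-bis(methoxymethoxy)phenyl]prop-2-ynoate | COCOc1ccc(C#CC(=O)OCC#CCO[Si](C)(C)C(C)(C)C)c(OCOC)c1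
F5 | step 6 | 7-[2,4-bis(methoxymethoxy)phenyl]-4-[(tert-butyldimethylsilyloxy)methyl]-2-benzofuran-1(3H)-one | COCOc1ccc(-c2ccc(CO[Si](C)(C)C(C)(C)C)c3COC(=O)c23)c(OCOC)c1
F6 | step 6 | {6-[2,4-bis(methoxymethoxy)phenyl]-3-[(tert-butyldimethylsilyloxy)methyl]-2-(hydroxymethyl)phenyl}bis[4-(methoxymethoxy)phenyl]methanol | COCOc1ccc(-c2ccc(CO[Si](C)(C)C(C)(C)C)c(CO)c2C(O)(c2ccc(OCOC)cc2)c2ccc(OCOC)cc2)c(OCOC)c1
F7 | step 9 | {6-[2,4-bis(methoxymethoxy)phenyl]-3-[(tert-butyldimethylsilyloxy)methyl]-2-(2,2-dibromoethenyl)phenyl}bis[4-(methoxymethoxy)phenyl]methanol | COCOc1ccc(-c2ccc(CO[Si](C)(C)C(C)(C)C)c(C=C(Br)Br)c2C(O)(c2ccc(OCOC)cc2)c2ccc(OCOC)cc2)c(OCOC)c1
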